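The rate constants are not given, so the reckoning starts from what Monday's run shows: target reached 8.1% of the substrate charged by 4.00 h, a reading with a scatter of 0.5 percentage points.

| setting | Monday's | violet | blue |
|---|---|---|---|
| substrate | 1.5 M | 1.0 M | 1.0 M |
| partner | 2 M | 2.00 M | 2.60 M |
| rival reagent | 0.80 M | 0.800 M | 0.800 M |
| remark | run made earlier |  |  |
| time |  | 20 h | 20 h |

Monday's run (percent of the substrate charged)

| time / h | target / % |
|---|---|
| 0.200 | 0.2 |
| 0.667 | 2.2 |
| 1.00 | 2.3 |
| 1.50 | 3.9 |
| 2.50 | 5.2 |
| 3.00 | 4.5 |
| 4.00 | 8.1 |

(standard deviation of a reading: 0.5 percentage points)



1. which of the two there is more of at the end, violet (target / side product)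
2. which of the two there is more of at the end, blue (target / side product)
3. final target, as a percentage of the substrate charged, in violet
4. final target, as a percentage of the substrate charged, in blue

Counted in percent of the charge, the substrate's own amount cancels if the step is first order in it. The hourly fraction then follows partner, a pseudo-first-order decay of substrate. These orders are assumed, since a single recipe does not test them.

Fraction per hour on Monday = 8.1% / 4.00 h = 0.0203 h⁻¹

Violet = 0.0203 h⁻¹ × 2.00 M / 2 M × 20 h = 0.405

Blue = 0.0203 h⁻¹ × 2.60 M / 2 M × 20 h = 0.527

This partner exposure, Monday's hourly fraction scaled to the flask's partner charge and multiplied by its time, counts the lifetimes of substrate toward target that the flask is given. With no other exit for substrate and partner held at its charge, target = 1 − exp(−exposure). That own reckoning gives 33.3% in violet and 40.9% in blue.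

One number is not enough. Monday's readings hold no side product, so these percentages describe target without a competitor, and which product leads is not read from them.

The forecast names target in violet and target in blue, with 27% and 33% of target, and calls the choice “a weak guess, based on partner outnumbering rival”.

The flasks give 20.9% of target in violet and 24.8% in blue. The side product leads in both, at 34.1% in violet and 33.2% in blue.

    substrate + rival reagent → side product (k = 7.00 × 10⁻⁴ L mol⁻¹ min⁻¹)
    2 partner → self-condensation product (k = 1.60 × 10⁻⁴ L mol⁻¹ min⁻¹)
    substrate + partner → target (k = 1.80 × 10⁻⁴ L mol⁻¹ min⁻¹)

Violet's target reaches 0.628 of the percentage reckoned from its exposure. Part of the gap comes from two things acting together, partner going to self-condensation product and the reading at 20 h and not ten times later: without that step violet gives 25.9% of target against 20.9%, and at 200 h it gives 34.4%. In blue the same pair acts, with 32.1% of target without the step and 38.1% at 200 h. A neighbour of violet charged with 0.80 M of partner has an exposure of 0.162, which reckons to 15.0% of target. That flask stands at 10.3%, or 0.687 of its reckoned percentage.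

All runs were generated by integration for substances that don't exist; scatter was added.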